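(The data are calculated with made-up constants, noise included.)

| flask | substrate | partner | time |
|---|---|---|---|
| Wednesday's | 0.120 M | 0.300 M |  |
| Friday's | 0.120 M | 0.600 M |  |
| Sunday's | 0.180 M | 0.300 M |  |
| Saturday's | 0.360 M | 0.900 M | 33 min |

| Wednesday's run: time / min | Wednesday's run: [target] / M | Friday's run: time / min | Friday's run: [target] / M | Sunday's run: time / min | Sunday's run: [target] / M |
|---|---|---|---|---|---|
| 1.3 | 0.0043 | 1.3 | 0.0036 | 1.3 | 0.0052 |
| 2.3 | 0.0088 | 2.3 | 0.0112 | 2.3 | 0.0125 |
| 3.9 | 0.0166 | 3.9 | 0.0210 | 3.9 | 0.0238 |
| 6.6 | 0.0298 | 6.6 | 0.0359 | 6.6 | 0.0442 |
| 11 | 0.0430 | 11 | 0.0528 | 11 | 0.0669 |
| 19 | 0.0574 | 19 | 0.0703 | 19 | 0.0870 |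
| 33 | 0.0684 | 33 | 0.0798 | 33 | 0.0986 |

(standard deviation of a reading: 0.001 M)

- Overall: substrate + partner -> target.
- Constant volume, constant temperature.
- What is held in complexes is read along with the free species.
- "The second partner" is partner.
- An order is taken over about fifteen percent of the charge, up and down.

- the exponent of [partner] in the starting rate at the charge of the Wednesday's run (at the point where two percent of the substrate have become target)
- the exponent of [substrate] in the starting rate at the charge of the Wednesday's run (at the point where two percent of the substrate have become target) (one fixed amount of target, the same in the runs compared)
- target in the Saturday's run at 33 min, as a share of the substrate charged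
- which of these the readings show (the two partners rest in a complex / the product binds the second partner / nothing beyond the main steps / the second partner is lost in pairs / the second partner pairs with itself / the product binds the substrate)

**Early readings.** At 1.3 min, Wednesday's, Friday's and Sunday's flasks read 0.0043 M, 0.0036 M and 0.0052 M, and one scatter is a quarter of Wednesday's reading there, so you can't carry those numbers to Saturday's flask. Saturday's flask is asked at 33 min, the time of each run's last reading, so use the last readings, each as a share of its substrate, the limiting reagent.

**The rule.** Saturday's flask keeps Wednesday's proportion of substrate to partner but multiplies both charges by 3.00. Add two slopes of the logarithm of the share against the logarithm of the charge: Friday against Wednesday gives the slope for partner, and Sunday against Wednesday the slope for substrate.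

**What matters.** One scatter in Wednesday's last reading moves the answer by 4.82% of itself, because that reading enters both slopes. One scatter in Sunday's moves it by 2.75%, and in Friday's by 1.99%. So Wednesday's reading counts for more than either other.

**The number.** The shares are 57.0% on Wednesday, 66.5% on Friday and 54.8% on Sunday, so the sum is 0.124. This is the charge exponent: the power of the whole charge by which the share at that time grows while the proportion is held. My reckoning for Saturday's flask is 65.3%, give or take 3.8 percentage points from the scatter of those three readings, which is the band I use below.

**The forecast.** It gave 71%, higher than my reckoning, with partner exponent 0.4, substrate exponent 1 and the verdict "the second partner is lost in pairs". One of its grounds: “All runs stall well short of completion although partner is in excess”.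

**The flask.** The partner exponent is 0.30, the substrate exponent 0.65, Saturday's share 69.5%, and the verdict "the second partner pairs with itself".

    substrate → intermediate (0.1110 min⁻¹)
    intermediate + partner → target (4.104 M⁻¹ min⁻¹)
    intermediate → side product (0.2640 min⁻¹)
    2 partner ⇌ idle reagent dimer, settled at all times (11.50 M⁻¹)

**Pairing.** Saturday's 69.5% lies 4.2 points above my reckoning, about one band. Counted from Wednesday's share, it means a charge exponent of 0.181, higher than 0.124. Partner pairing into the idle reagent dimer is the main reason Saturday's share stops short. Saturday's flask with pairing taken away gives 89.4% against 69.5%.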